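(The numbers in the tables were generated by integration for an exercise, noise included.)

Follow E.

| flask | Z | D | E | remark | time |
|---|---|---|---|---|---|
| south | 0.81 M | 0.60 equiv | 1 equiv | run made earlier |  |
| north-east | 0.81 M | 2.4 equiv | 1 equiv | run made earlier |  |
| south-east | 0.81 M | 1.2 equiv | 0.50 equiv | run made earlier |  |
| flask | 0.81 M | 1.20 equiv | 1.00 equiv |  | 8.0 min |

- south (time / min: Z / %, X / %): 0.417: 80.7, 0.7; 1.33: 59.0, 1.2; 2.00: 50.7, 1.8; 3.00: 43.3, 3.8; 5.00: 34.3, 7.0
- north-east (time / min: Z / %, X / %): 0.417: 82.0, 0.3; 1.33: 66.0, 2.4; 2.00: 61.5, 5.1; 3.00: 58.1, 8.4; 5.00: 55.9, 12.3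
- south-east (time / min: Z / %, X / %): 0.417: 89.5, 0; 1.33: 79.5, 0; 2.00: 74.8, 1.0; 3.00: 71.6, 2.3; 5.00: 69.3, 3.7

(readings scatter by 0.3 percentage points)

1. at 8.0 min, what has stopped the reaction, if anything has (it is still moving / all of Z has reacted / forward and back rates have come level / D has run out first)
2. conversion of Z at 8.0 min
3. amount of X at 8.0 min, in percent of the Z charged
4. amount of Q at 8.0 min, in percent of the Z charged
5. amount of L at 8.0 min, in percent of the Z charged

- the numbers in the tables scatter with a standard deviation of 0.3 percentage points
- steps under discussion: Q + G <-> X; E + D -> G; X <-> L; 2 G -> J; Z + E -> Q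
- the reaction counts as stopped when no species that holds the Z changes by six tenths of a point or more over the second half of the time

Z and D both consume E, in Z + E -> Q and E + D -> G. Both rates carry cE, so E divides between them as S·cZ to cD, where S is the ratio of the two rate constants. Integrated, this makes S a ratio of logarithms. The north-east run gives 2.19 for S, the selectivity factor: the logarithm of the fraction of Z left over the logarithm of the fraction of D left. That reading assumes E is gone. But Z in the north-east run still fell 2.2 percentage points between its last two readings. The south-east run, with other charges, reads 2.09, a little less than the north-east value, so S stands as a reading with that much doubt.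

In the flask, the starting concentrations give Z a share of 64.6 % of E. Yet at that share Z loses a larger fraction of its charge than D does, so the share falls as E is used. Replacing the curves of cZ and cD by their means gives Z a share of 59.2 %. Applied to the full 1.00 equiv of E, that share is the Z consumed, which leaves Z at 40.8 %. The curves are not straight, however. Put back into the logarithmic form, that Z gives 2.16, and this gap from S is smaller than the gap between the two runs. The error of the mean therefore lies within the spread of the two readings. One doubt remains: the reckoning spends the full charge of E, while X in the north-east run still rose 3.9 points over its last interval. As an estimate, the flask is taken as still moving, with conversion near 59.2 % or slightly under. S speaks of Z and D; how Q, X and L divide the converted Z lies outside it.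

The forecast gives 59 % conversion, 13 % X, 44 % Q and 2 % L, calls the flask "it is still moving", and notes: “L was never measured”. The flask gives 58.9 % conversion, 13.3 % X, 35.9 % Q and 9.78 % L, and the verdict is "it is still moving".

    Q + G ⇌ X (K = 22.0 M⁻¹, k = 0.00790 M⁻¹ s⁻¹)
    E + D → G (k = 0.00540 M⁻¹ s⁻¹)
    X ⇌ L (K = 1.10, k = 0.00500 s⁻¹)
    2 G → J (k = 1.50 × 10⁻⁴ M⁻¹ s⁻¹)
    Z + E → Q (k = 0.0120 M⁻¹ s⁻¹)

The flask's Z and D at 8.00 min read S as 2.22. The neighbouring flask holds 0.480 equiv of D, all else as charged. Its starting share for Z is 82.0 %, and the mean reckoning lowers this to 76.8 %. That flask keeps 6.79 % of its E, so the reckoning gives 71.6 % conversion, and it shows 72.2 %. Its Z left, 27.8 %, and D left, 56.2 %, read S as 2.22.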